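**Retrosynthetic overview**

- Numbering: lactone O1, C2 (C=O), C3, C4, C5; the exocyclic C6H carries ring A (3,4-dihydroxy-5-methoxyphenyl) and C7H2 on C4 carries ring B (4-hydroxy-3-methoxyphenyl). The strategy rests on C4, the only stereocentre, being the junction of C3, C5 and C7.
- The lactone, the only ring made, is closed late by oxidative lactonisation of the allylic 1,4-diol (C2–OH, C5–OH). C5 comes from one-carbon homologation of a boron placed on C4.
- C3–C4 and C7–ring B are formed in one operation from three fragments: the alkenyllithium of (E)-vinyl iodide 9 (C2, C3, C6, ring A), vinylboronate 15 (C4, C7) and ring B triflate 14.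
- 9 comes from 3,4-dihydroxy-5-methoxybenzaldehyde through an ynoate, syn hydrostannation and iodination, which fixes ring A cis to C2. 14 comes from vanillin.

Key step: step 10

**Remarks on the chemistry (assumptions)**

- Ring A is taken from commercial 3,4-dihydroxy-5-methoxybenzaldehyde, because electrophilic halogenation of 3-methoxycatechol would not go para to the central hydroxyl.
- MandyPhos means 1,1′-bis(diphenylphosphino)-2,2′-bis[α-(dimethylamino)benzyl]ferrocene, C52H50FeN2P2. The (Rp,Rp) antipode is specified on the assumption that the (Sp,Sp) ligand gives the opposite configuration at the boron-bearing carbon; the sense should be confirmed on a model coupling, and both antipodes are commercial.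

**Route**

Step 1
Reactants: 1 3,4-dihydroxy-5-methoxybenzaldehyde
Product: 2 3,4-bis(tert-butyldimethylsilyloxy)-5-methoxybenzaldehyde
Conditions: TBSCl (2.5 equiv), imidazole, DMF, rt
Reagents that add atoms: tert-butyldimethylsilyl chloride (CC(C)(C)[Si](C)(C)Cl)
Why: Imidazole-promoted silylation of both phenols proceeds without touching the aldehyde.

Step 2
Reactants: 2 3,4-bis(tert-butyldimethylsilyloxy)-5-methoxybenzaldehyde
Product: 3 1-(2,2-dibromovinyl)-3,4-bis(tert-butyldimethylsilyloxy)-5-methoxybenzene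
Conditions: CBr4, PPh3, CH2Cl2, 0 °C
Reagents that add atoms: carbon tetrabromide (BrC(Br)(Br)Br)
Why: Ramirez dibromo-olefination (first stage of the Corey–Fuchs sequence), a Wittig reaction of the ylide Ph3P=CBr2 with the aromatic aldehyde.

Step 3
Reactants: 3 1-(2,2-dibromovinyl)-3,4-bis(tert-butyldimethylsilyloxy)-5-methoxybenzene
Product: 5 methyl 3-[3,4-bis(tert-butyldimethylsilyloxy)-5-methoxyphenyl]prop-2-ynoate, via lithium arylacetylide 4 (not isolated)
Conditions: n-BuLi (2.1 equiv), THF, −78 °C; then ClCO2Me, −78 °C → rt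
Reagents that add atoms: methyl chloroformate (COC(=O)Cl)
Why: Second stage of the Corey–Fuchs sequence, in which n-BuLi converts the dibromoalkene into the lithium acetylide and this is C-acylated by the chloroformate; aryl silyl ethers tolerate n-BuLi at −78 °C.

Step 4
Reactants: 5 methyl 3-[3,4-bis(tert-butyldimethylsilyloxy)-5-methoxyphenyl]prop-2-ynoate
Product: 7 methyl (E)-3-[3,4-bis(tert-butyldimethylsilyloxy)-5-methoxyphenyl]-2-iodoprop-2-enoate (iodine trans to ring A, ester cis to ring A), via α-stannyl acrylate 6 (not isolated)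
Conditions: Bu3SnH, Pd(PPh3)4 (2 mol %), THF, 0 °C → rt; then I2, CH2Cl2, 0 °C, dark
Reagents that add atoms: tributyltin hydride (CCCC[SnH](CCCC)CCCC); iodine (II)
Why: Palladium-catalysed syn hydrostannation of a 2-ynoate delivers hydride to the β-carbon (C6) and tin to the ester-bearing carbon (C3), so the ester ends cis to ring A, and iododestannylation then replaces tin with retention of geometry.

Step 5
Reactants: 7 methyl (E)-3-[3,4-bis(tert-butyldimethylsilyloxy)-5-methoxyphenyl]-2-iodoprop-2-enoate
Product: 8 (E)-3-[3,4-bis(tert-butyldimethylsilyloxy)-5-methoxyphenyl]-2-iodoprop-2-en-1-ol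
Conditions: i-Bu2AlH (2.2 equiv), CH2Cl2, −78 °C; aq. KNaC4H4O6 work-up
Reagents that add atoms: none
Why: 1,2-Reduction of the enoate by i-Bu2AlH at low temperature gives the allylic alcohol (C2) and leaves the vinyl C–I bond and the alkene geometry untouched.

Step 6
Reactants: 8 (E)-3-[3,4-bis(tert-butyldimethylsilyloxy)-5-methoxyphenyl]-2-iodoprop-2-en-1-ol
Product: 9 (E)-vinyl iodide, triethyl{[(E)-3-[3,4-bis(tert-butyldimethylsilyloxy)-5-methoxyphenyl]-2-iodoprop-2-en-1-yl]oxy}silane
Conditions: Et3SiCl, imidazole, CH2Cl2, 0 °C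
Reagents that add atoms: chlorotriethylsilane (CC[Si](Cl)(CC)CC)
Why: Standard silylation of a primary allylic alcohol gives an ether that survives t-BuLi at −78 °C and is later removed by mild acid without loss of the aryl silyl ethers.

Step 7
Reactants: 10 vanillin
Product: 11 4-(tert-butyldimethylsilyloxy)-3-methoxybenzaldehyde
Conditions: TBSCl, imidazole, DMF, rt
Reagents that add atoms: tert-butyldimethylsilyl chloride (CC(C)(C)[Si](C)(C)Cl)
Why: Imidazole-promoted silylation of the phenol.

Step 8
Reactants: 11 4-(tert-butyldimethylsilyloxy)-3-methoxybenzaldehyde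
Product: 13 4-(tert-butyldimethylsilyloxy)-3-methoxyphenol, via aryl formate 12 (not isolated)
Conditions: mCPBA, CH2Cl2, 0 °C → rt; then Et3N (cat.), MeOH, 0 °C
Reagents that add atoms: 3-chloroperbenzoic acid (O=C(OO)c1cccc(Cl)c1)
Why: Baeyer–Villiger (Dakin-type) oxidation, in which the electron-rich aryl group migrates to oxygen to give the formate, which mild methanolysis cleaves without touching the aryl silyl ether.

Step 9
Reactants: 13 4-(tert-butyldimethylsilyloxy)-3-methoxyphenol
Product: 14 4-(tert-butyldimethylsilyloxy)-3-methoxyphenyl trifluoromethanesulfonate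
Conditions: Tf2O, pyridine, CH2Cl2, 0 °C
Reagents that add atoms: trifluoromethanesulfonic anhydride (O=S(=O)(OS(=O)(=O)C(F)(F)F)C(F)(F)F)
Why: O-Sulfonylation of the phenol gives the halide-free electrophile for the coupling.

Step 10
Reactants: 9 (E)-vinyl iodide; 15 vinylboronic acid pinacol ester; 14 4-(tert-butyldimethylsilyloxy)-3-methoxyphenyl trifluoromethanesulfonate
Product: 18 (S)-allylic pinacol boronate, ring B–C7H2–C4H(Bpin)–C3(CH2OSiEt3)=C6H–ring A with ring A cis to CH2OSiEt3, via alkenyllithium 16 (not isolated), via lithium bis(alkenyl)borate 17 (not isolated)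
Conditions: 9, t-BuLi (2.0 equiv), Et2O, −78 °C; 15, −78 °C → rt; evaporate, THF; KOTf (2 equiv), Pd(OAc)2 (2 mol %), (Rp,Rp)-MandyPhos (C52H50FeN2P2, 2.4 mol %), 14, 60 °C
Reagents that add atoms: none
Why: Iodine–lithium exchange with retention gives alkenyllithium 16, which adds to the boron of 15 to form the four-coordinate borate 17; zerovalent palladium inserts into the C–O bond of triflate 14, the resulting cationic divalent arylpalladium binds the unsubstituted vinyl group of 17 and induces 1,2-migration of the alkenyl group from boron to C4 anti to palladium, and reductive elimination joins C7 to ring B. The closest known reaction type is the Pd(OAc)2/MandyPhos-catalysed enantioselective conjunctive cross-coupling of bis(alkenyl)borates with aryl triflates, which gives α-chiral allylic boronates; the α-branched migrating group is a more hindered member of that class. No ring is closed. The single new stereocentre C4 is set by the chiral bisphosphine, which selects the face of the bound vinyl group to which the alkenyl group migrates (reagent control, as the substrate has no other stereocentre). The step needs site selectivity between the two alkenes on boron, secured because the trisubstituted aryl-bearing alkene binds palladium far less well than the bare vinyl group, and it needs the alkenyl group to keep its geometry, which is inherent in a 1,2-shift of an sp2 carbon. KOTf removes the iodide left by the exchange as KI, so the palladium centre stays cationic.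

Step 11
Reactants: 18 (S)-allylic pinacol boronate
Product: 21 (S,Z)-2-[4-(tert-butyldimethylsilyloxy)-3-methoxybenzyl]-4-[3,4-bis(tert-butyldimethylsilyloxy)-5-methoxyphenyl]-3-[(triethylsilyloxy)methyl]but-3-en-1-ol, via chloromethyl borate 19 (not isolated), via homologated pinacol boronate 20 (not isolated)
Conditions: ClCH2I, n-BuLi, THF, −78 °C → rt; then NaBO3·4H2O, THF/H2O, rt
Reagents that add atoms: chloroiodomethane (ClCI); sodium perborate (tetrahydrate used) ([Na+].[O-]OB=O)
Why: Matteson homologation, in which LiCH2Cl made in situ adds to boron and C4 migrates from boron to CH2 with loss of chloride and retention at C4, followed by perborate oxidation of the primary C–B bond to the C5 alcohol under conditions mild enough for the aryl silyl ethers.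

Step 12
Reactants: 21 (S,Z)-mono-triethylsilyl alcohol
Product: 22 (S,Z)-2-{[3,4-bis(tert-butyldimethylsilyloxy)-5-methoxyphenyl]methylidene}-3-[4-(tert-butyldimethylsilyloxy)-3-methoxybenzyl]butane-1,4-diol (ring A cis to the allylic CH2OH)
Conditions: PPTS (cat.), MeOH/CH2Cl2, 0 °C
Reagents that add atoms: none
Why: Acid-catalysed methanolysis removes the primary triethylsilyl ether far faster than the acid-stable aryl tert-butyldimethylsilyl ethers.

Step 13
Reactants: 22 (S,Z)-allylic 1,4-diol
Product: 25 (S,Z)-3-{[3,4-bis(tert-butyldimethylsilyloxy)-5-methoxyphenyl]methylidene}-4-[4-(tert-butyldimethylsilyloxy)-3-methoxybenzyl]dihydrofuran-2(3H)-one, via hydroxy enal 23 (not isolated), via lactol 24 (not isolated)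
Conditions: MnO2 (activated, excess), CH2Cl2, rt, dark
Reagents that add atoms: none
Why: MnO2 oxidative lactonisation, in which only the allylic C2 alcohol is oxidised to the enal, the C5 hydroxyl closes the five-membered lactol (5-exo-trig), and the lactol, again allylic, is oxidised to the lactone; C4 and the alkene geometry are not touched.

Step 14
Reactants: 25 tris-silylated (S,Z)-lactone
Product: 26 (S,Z)-3-[(3,4-dihydroxy-5-methoxyphenyl)methylidene]-4-(4-hydroxy-3-methoxybenzyl)dihydrofuran-2(3H)-one (target)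
Conditions: Bu4NF, AcOH, THF, 0 °C, argon, dark
Reagents that add atoms: none
Why: Fluoride cleaves the three aryl Si–O bonds, and the acetic acid buffer keeps the phenoxide concentration low so the Z-alkene, the catechol and the lactone should survive.

**Compound list**

1 | 3,4-dihydroxy-5-methoxybenzaldehyde | COc1cc(C=O)cc(O)c1O | starting material
2 | 3,4-bis(tert-butyldimethylsilyloxy)-5-methoxybenzaldehyde | COc1cc(C=O)cc(O[Si](C)(C)C(C)(C)C)c1O[Si](C)(C)C(C)(C)C | intermediate
3 | 1-(2,2-dibromovinyl)-3,4-bis(tert-butyldimethylsilyloxy)-5-methoxybenzene | COc1cc(C=C(Br)Br)cc(O[Si](C)(C)C(C)(C)C)c1O[Si](C)(C)C(C)(C)C | intermediate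
4 | lithium arylacetylide | COc1cc(C#C[Li])cc(O[Si](C)(C)C(C)(C)C)c1O[Si](C)(C)C(C)(C)C | intermediate (not isolated)
5 | methyl 3-[3,4-bis(tert-butyldimethylsilyloxy)-5-methoxyphenyl]prop-2-ynoate | COC(=O)C#Cc1cc(OC)c(O[Si](C)(C)C(C)(C)C)c(O[Si](C)(C)C(C)(C)C)c1 | intermediate
6 | methyl (E)-3-aryl-2-(tributylstannyl)prop-2-enoate (tin trans to ring A) | CCCC[Sn](CCCC)(CCCC)/C(C(=O)OC)=C/c1cc(OC)c(O[Si](C)(C)C(C)(C)C)c(O[Si](C)(C)C(C)(C)C)c1 | intermediate (not isolated)
7 | methyl (E)-3-[3,4-bis(tert-butyldimethylsilyloxy)-5-methoxyphenyl]-2-iodoprop-2-enoate | I/C(C(=O)OC)=C/c1cc(OC)c(O[Si](C)(C)C(C)(C)C)c(O[Si](C)(C)C(C)(C)C)c1 | intermediate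
8 | (E)-3-[3,4-bis(tert-butyldimethylsilyloxy)-5-methoxyphenyl]-2-iodoprop-2-en-1-ol | I/C(CO)=C/c1cc(OC)c(O[Si](C)(C)C(C)(C)C)c(O[Si](C)(C)C(C)(C)C)c1 | intermediate
9 | (E)-vinyl iodide, triethylsilyl ether of 8 | I/C(CO[Si](CC)(CC)CC)=C/c1cc(OC)c(O[Si](C)(C)C(C)(C)C)c(O[Si](C)(C)C(C)(C)C)c1 | intermediate
10 | vanillin | COc1cc(C=O)ccc1O | starting material
11 | 4-(tert-butyldimethylsilyloxy)-3-methoxybenzaldehyde | COc1cc(C=O)ccc1O[Si](C)(C)C(C)(C)C | intermediate
12 | 4-(tert-butyldimethylsilyloxy)-3-methoxyphenyl formate | COc1cc(OC=O)ccc1O[Si](C)(C)C(C)(C)C | intermediate (not isolated)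
13 | 4-(tert-butyldimethylsilyloxy)-3-methoxyphenol | COc1cc(O)ccc1O[Si](C)(C)C(C)(C)C | intermediate
14 | 4-(tert-butyldimethylsilyloxy)-3-methoxyphenyl trifluoromethanesulfonate | COc1cc(OS(=O)(=O)C(F)(F)F)ccc1O[Si](C)(C)C(C)(C)C | intermediate
15 | vinylboronic acid pinacol ester | C=CB1OC(C)(C)C(C)(C)O1 | starting material
16 | alkenyllithium from 9 (lithium trans to ring A) | [Li]/C(CO[Si](CC)(CC)CC)=C/c1cc(OC)c(O[Si](C)(C)C(C)(C)C)c(O[Si](C)(C)C(C)(C)C)c1 | intermediate (not isolated)
17 | lithium bis(alkenyl)(pinacolato)borate | [Li+].C=C[B-]1(OC(C)(C)C(C)(C)O1)/C(CO[Si](CC)(CC)CC)=C/c1cc(OC)c(O[Si](C)(C)C(C)(C)C)c(O[Si](C)(C)C(C)(C)C)c1 | intermediate (not isolated)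
18 | (S)-allylic pinacol boronate, boron on C4, ring A cis to CH2OSiEt3 | COc1cc(C[C@H](B2OC(C)(C)C(C)(C)O2)/C(CO[Si](CC)(CC)CC)=C/c2cc(OC)c(O[Si](C)(C)C(C)(C)C)c(O[Si](C)(C)C(C)(C)C)c2)ccc1O[Si](C)(C)C(C)(C)C | intermediate
19 | lithium (chloromethyl)borate of 18 | [Li+].COc1cc(C[C@H]([B-]2(CCl)OC(C)(C)C(C)(C)O2)/C(CO[Si](CC)(CC)CC)=C/c2cc(OC)c(O[Si](C)(C)C(C)(C)C)c(O[Si](C)(C)C(C)(C)C)c2)ccc1O[Si](C)(C)C(C)(C)C | intermediate (not isolated)
20 | (S)-homologated primary pinacol boronate (C5–B) | COc1cc(C[C@H](CB2OC(C)(C)C(C)(C)O2)/C(CO[Si](CC)(CC)CC)=C/c2cc(OC)c(O[Si](C)(C)C(C)(C)C)c(O[Si](C)(C)C(C)(C)C)c2)ccc1O[Si](C)(C)C(C)(C)C | intermediate (not isolated)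
21 | (S,Z)-C5 alcohol, C2–O triethylsilyl ether | COc1cc(C[C@H](CO)/C(CO[Si](CC)(CC)CC)=C/c2cc(OC)c(O[Si](C)(C)C(C)(C)C)c(O[Si](C)(C)C(C)(C)C)c2)ccc1O[Si](C)(C)C(C)(C)C | intermediate
22 | (S,Z)-allylic 1,4-diol | COc1cc(C[C@H](CO)/C(CO)=C/c2cc(OC)c(O[Si](C)(C)C(C)(C)C)c(O[Si](C)(C)C(C)(C)C)c2)ccc1O[Si](C)(C)C(C)(C)C | intermediate
23 | (S)-hydroxy enal (ring A cis to CHO) | COc1cc(C[C@H](CO)/C(C=O)=C/c2cc(OC)c(O[Si](C)(C)C(C)(C)C)c(O[Si](C)(C)C(C)(C)C)c2)ccc1O[Si](C)(C)C(C)(C)C | intermediate (not isolated)
24 | lactol (mixture at C2) | COc1cc(C[C@@H]2COC(O)/C2=C\c2cc(OC)c(O[Si](C)(C)C(C)(C)C)c(O[Si](C)(C)C(C)(C)C)c2)ccc1O[Si](C)(C)C(C)(C)C | intermediate (not isolated)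
25 | tris-silylated (S,Z)-lactone | COc1cc(C[C@@H]2COC(=O)/C2=C\c2cc(OC)c(O[Si](C)(C)C(C)(C)C)c(O[Si](C)(C)C(C)(C)C)c2)ccc1O[Si](C)(C)C(C)(C)C | intermediate
26 | (S,Z)-3-[(3,4-dihydroxy-5-methoxyphenyl)methylidene]-4-(4-hydroxy-3-methoxybenzyl)dihydrofuran-2(3H)-one | COc1cc(C[C@@H]2COC(=O)/C2=C\c2cc(O)c(O)c(OC)c2)ccc1O | target

**Step count**

Total: 14 steps. Longest linear sequence: 11 steps (steps 1–6 and 10–14).

**Steps most likely to fail**

1. Step 10. The alkenyllithium may be lost before it reaches boron, by migration of the triethylsilyl group from oxygen to the lithiated carbon or by loss of silanolate to an allene. Iodide from the exchange may also bind the cationic arylpalladium and block alkene binding. The fallback sets out from 9 and avoids both the alkenyllithium and the iodide. Miyaura borylation of 9 (B2pin2, PdCl2(dppf) with dppf = 1,1′-bis(diphenylphosphino)ferrocene, KOPh, toluene, 50 °C) should give, with retention, the alkenyl pinacol boronate F1. Halide-free vinyllithium (from Sn(CH=CH2)4 and n-BuLi) adds to F1 to give the same borate 17. Coupling with 14 under Pd(OAc)2 and MandyPhos as in step 10 returns to the route at 18.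

2. Step 11. Capture of the short-lived LiCH2Cl by the hindered, α-branched secondary boronate may be slower than decomposition of the carbenoid. Unchanged 18 would then be oxidised to the secondary allylic alcohol. The fallback sets out from 18 and uses the more persistent dichloromethyl carbenoid. LiCHCl2 (CH2Cl2, n-BuLi, THF, −100 °C) and then ZnCl2 should give the α-chloro boronate F2, a mixture at the new carbon that is of no consequence. LiBHEt3 then replaces chloride by hydride through a borate 1,2-hydride shift and returns to the route at 20, which is oxidised with NaBO3·4H2O to 21 as before.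

3. Step 14. Under basic fluoride the ring A phenoxide, conjugated through C6=C3 with the lactone carbonyl, may allow Z to E equilibration, and the free catechol may be oxidised by air. The fallback sets out from 25 and never lets a phenoxide accumulate. CsF and Ac2O in DMF at rt exchange the silyl groups for acetates in one pot to give the triacetate F3. Near-neutral deacetylation (NH4OAc, MeOH/H2O, rt) returns to the route at 26.

**Further compounds**

F1 | step 10 | alkenyl pinacol boronate from 9 (boron trans to ring A) | CC1(C)OB(OC1(C)C)/C(CO[Si](CC)(CC)CC)=C/c1cc(OC)c(O[Si](C)(C)C(C)(C)C)c(O[Si](C)(C)C(C)(C)C)c1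
F2 | step 11 | α-chloro pinacol boronate from 18 (mixture at the chlorinated carbon) | COc1cc(C[C@H](C(Cl)B2OC(C)(C)C(C)(C)O2)/C(CO[Si](CC)(CC)CC)=C/c2cc(OC)c(O[Si](C)(C)C(C)(C)C)c(O[Si](C)(C)C(C)(C)C)c2)ccc1O[Si](C)(C)C(C)(C)C
F3 | step 14 | triacetate of the target | COc1cc(C[C@@H]2COC(=O)/C2=C\c2cc(OC)c(OC(C)=O)c(OC(C)=O)c2)ccc1OC(C)=O
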